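The route rests on cutting the dihydrofuran ring of the target at its O1–C2 and C2–C3 bonds. The C3 methylene sits on ring carbon C3a between two oxygenated carbons (C4 and C7a), and the C2 stereocentre carries the CMe2OH carbon, an ester in disguise. This maps onto an ortho-quinone methide (O=C7a–C3a=CH2) and a one-carbon ester ylide. One [4+1] annulation therefore forms both bonds, the ring and the only stereocentre, with a cinchona ammonium group as chiral leaving group. Its precursor is a 4-O-benzyl isobutyrylphloroglucinol carrying a tosylmethyl group next to a free hydroxyl. Ester-to-carbinol conversion, debenzylation and dearomative gem-diprenylation finish the synthesis.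

Key step: step 4

Remarks on the chemistry (one line each):
- Structure check: the target has one stereocentre, C2 (S); O1 sits on the ring carbon next to the acyl-bearing carbon and the C3 methylene on the ring carbon next to the C4 carbonyl. CO2Me and CMe2OH hold the same CIP rank at C2, so the (2S) ester maps onto the (2S) carbinol and the target.
- Chiral amine: 9-O-methylquinidine or 9-O-methylquinine (the alkaloid is drawn without stereodescriptors here and in 9, 10 and 12), COc1ccc2nccc(C(OC)C3CC4CCN3CC4C=C)c2c1, a known reagent made from the parent alkaloid by one O-methylation (NaH, MeI) and recovered after use. Which pseudoenantiomeric alkaloid favours the (2S) ester must be settled by experiment, and the route is written for that one.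
- Precursor design: methyl bromoacetate is fully quaternised before the sulfone meets base, and the alkaloid hydroxyl is capped, so that neither a free alkylating agent nor an alkaloid OH can intercept the phenoxides or the ester.
- Sulfone formation is run in acid, where the benzylic hydroxyl is exchanged for sulfinate in its protonated state; the neutral ortho-quinone methide is set free only under the basic conditions of the annulation.

Step 1
Reactants: 1 phloroglucinol; 2 isobutyryl chloride
Product: 3 1-(2,4,6-trihydroxyphenyl)-2-methylpropan-1-one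
Conditions: AlCl3 (4 equiv), PhNO2, 65 °C; then ice/aq. HCl
Reagents that add atoms: none
Why: Friedel–Crafts C-acylation of the threefold-symmetric, strongly activated arene can give only one regioisomer, and complexation of the product ketone with AlCl3 deactivates it towards a second acylation.

Step 2
Reactants: 3 1-(2,4,6-trihydroxyphenyl)-2-methylpropan-1-one
Product: 4 1-[4-(benzyloxy)-2,6-dihydroxyphenyl]-2-methylpropan-1-one
Conditions: BnBr (1.0 equiv), K2CO3 (1.05 equiv), DMF, 0 °C to rt
Reagents that add atoms: benzyl bromide, BrCc1ccccc1
Why: Williamson etherification in which the 4-OH, the most acidic hydroxyl (para to the acyl group) and the one not engaged with or crowded by the ketone, should be benzylated first when base and halide are limited to one equivalent; leaving both ortho hydroxyls free keeps the two open ring positions equivalent for step 3.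

Step 3
Reactants: 4 1-[4-(benzyloxy)-2,6-dihydroxyphenyl]-2-methylpropan-1-one; 5 formaldehyde
Product: 7 1-{4-(benzyloxy)-2,6-dihydroxy-3-[(4-methylbenzenesulfonyl)methyl]phenyl}-2-methylpropan-1-one, via hydroxymethylphenol 6 (not isolated)
Conditions: TolSO2Na (3 equiv), 37% aq. CH2O (1.0 equiv, slow addition), HCO2H/H2O, THF, rt
Reagents that add atoms: sodium p-toluenesulfinate, [Na+].[O-]S(=O)c1ccc(C)cc1
Why: Three-component Mannich-type condensation of a phenol, an aldehyde and a sulfinate: hydroxymethylation ortho to a free hydroxyl gives 6, whose benzylic hydroxyl, once protonated in the formic acid medium, should be replaced by the sulfur of the excess sulfinate faster than by a second arene (acid-catalysed substitution at a benzylic carbon stabilised by two ring oxygens), while the equivalence of the two open positions of 4 removes any regiochemical question.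

Step 4
Reactants: 7 1-{4-(benzyloxy)-2,6-dihydroxy-3-[(4-methylbenzenesulfonyl)methyl]phenyl}-2-methylpropan-1-one; 8 methyl bromoacetate
Product: 13 methyl (2S)-4-(benzyloxy)-6-hydroxy-7-(2-methylpropanoyl)-2,3-dihydro-1-benzofuran-2-carboxylate, via ammonium bromide 9 (not isolated), via ammonium ylide 10 (not isolated), via ortho-quinone methide 11 (not isolated), via betaine 12 (not isolated)
Conditions: 9-O-methylquinidine or 9-O-methylquinine (1.3 equiv, the pseudoenantiomer that delivers (2S)-13), 8 (1.2 equiv), MeCN, rt, 16 h, evaporate; then 7 (1.0 equiv), Cs2CO3 (3 equiv), CH2Cl2, −20 °C to rt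
Reagents that add atoms: none
Why: Proposed new method: Cs2CO3 deprotonates the 2-OH of 7 (between the acyl group and the CH2Ts arm) and expels p-toluenesulfinate to give quinone methide 11, and it also converts ammonium salt 9 into ylide 10; the ylide carbon adds to the exocyclic CH2 of 11 (1,4-addition with rearomatisation) to give betaine 12, whose ortho phenoxide then displaces the amine. The closest known reaction type is the enantioselective [4+1] annulation of in situ ortho-quinone methides with cinchona-derived ammonium ylides, established for substituted methide carbons (trans-2,3-disubstituted dihydrobenzofurans), whereas here the methide carbon is an unsubstituted CH2 and the ring carries an acyl group and a second hydroxyl. The dihydrofuran ring closes by 5-exo-tet SN2 with inversion at the carbon that becomes C2. This only new stereocentre is acidic in 12 (flanked by ester and ammonium) and should epimerise, so the chiral cinchona ammonium leaving group has to let the (R)-betaine close faster than its epimer (dynamic kinetic resolution) to give (2S)-13. The step needs ring closure through the right oxygen and no O-alkylation of the phenols by bromoacetate: the 4-O-benzyl ether blocks the other oxygen next to the CH2, the 6-OH is para to it and cannot reach, and complete quaternisation of 8 before base is added leaves no free alkylating agent.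

Step 5
Reactants: 13 methyl (2S)-4-(benzyloxy)-6-hydroxy-7-(2-methylpropanoyl)-2,3-dihydro-1-benzofuran-2-carboxylate
Product: 15 1-[(2S)-4-(benzyloxy)-6-hydroxy-2-(2-hydroxypropan-2-yl)-2,3-dihydro-1-benzofuran-7-yl]-2-methylpropan-1-one, via methyl ketone 14 (not isolated)
Conditions: MeMgBr (4 equiv), THF, −40 °C to 0 °C; then H2O
Reagents that add atoms: methylmagnesium bromide, C[Mg]Br
Why: Double Grignard addition to the ester through methyl ketone 14: the first equivalent turns the 6-OH into a magnesium phenoxide chelated and conjugated to the hindered isobutyryl ketone (a vinylogous carboxylate), which should therefore be spared at low temperature, and no bond to C2 is made or broken, so the (2S) centre is carried through.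

Step 6
Reactants: 15 1-[(2S)-4-(benzyloxy)-6-hydroxy-2-(2-hydroxypropan-2-yl)-2,3-dihydro-1-benzofuran-7-yl]-2-methylpropan-1-one
Product: 16 1-[(2S)-4,6-dihydroxy-2-(2-hydroxypropan-2-yl)-2,3-dihydro-1-benzofuran-7-yl]-2-methylpropan-1-one
Conditions: H2 (1 atm), Pd/C (10% Pd on carbon), EtOAc/MeOH, rt
Reagents that add atoms: none
Why: Catalytic hydrogenolysis of the aryl benzyl ether, run before any alkene is present; the chelated aryl ketone, the tertiary alcohol and the non-benzylic O1–C2 bond should be inert under these conditions.

Step 7
Reactants: 16 1-[(2S)-4,6-dihydroxy-2-(2-hydroxypropan-2-yl)-2,3-dihydro-1-benzofuran-7-yl]-2-methylpropan-1-one; 17 prenyl bromide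
Product: 19 garcinielliptone HD, via monoprenyl phenol 18 (not isolated)
Conditions: 17 (2.3 equiv), NaOMe (3 equiv), MeOH, 0 °C to rt; then dilute aq. HCl
Reagents that add atoms: none
Why: Base-mediated dearomative C-alkylation of an acylphloroglucinol (lupulone-type gem-diprenylation): C5 is the only unsubstituted ring carbon and lies between two oxygenated carbons, so it should take the first prenyl group to give 18 and then the second, because alkylation at the same carbon leads to the stabilised enolised β-triketone, with the protic solvent tempering O-alkylation and the remote C2 centre untouched.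

Compound list
1 | phloroglucinol (benzene-1,3,5-triol) | Oc1cc(O)cc(O)c1 | starting material
2 | isobutyryl chloride (2-methylpropanoyl chloride) | CC(C)C(Cl)=O | starting material
3 | 1-(2,4,6-trihydroxyphenyl)-2-methylpropan-1-one | CC(C)C(=O)c1c(O)cc(O)cc1O | intermediate
4 | 1-[4-(benzyloxy)-2,6-dihydroxyphenyl]-2-methylpropan-1-one | CC(C)C(=O)c1c(O)cc(OCc2ccccc2)cc1O | intermediate
5 | formaldehyde (used as its 37% aqueous solution) | C=O | starting material
6 | 1-[4-(benzyloxy)-2,6-dihydroxy-3-(hydroxymethyl)phenyl]-2-methylpropan-1-one | CC(C)C(=O)c1c(O)cc(OCc2ccccc2)c(CO)c1O | intermediate (not isolated)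
7 | 1-{4-(benzyloxy)-2,6-dihydroxy-3-[(4-methylbenzenesulfonyl)methyl]phenyl}-2-methylpropan-1-one | CC(C)C(=O)c1c(O)cc(OCc2ccccc2)c(CS(=O)(=O)c2ccc(C)cc2)c1O | intermediate
8 | methyl bromoacetate | COC(=O)CBr | starting material
9 | N-(2-methoxy-2-oxoethyl)-9-O-methylquinidinium or -quininium bromide (alkylated at the quinuclidine nitrogen) | COc1ccc2nccc(C(OC)C3CC4CC[N+]3(CC(=O)OC)CC4C=C)c2c1.[Br-] | intermediate (not isolated)
10 | ammonium ylide of 9 (carbanion at the N–CH carbon next to the ester) | COc1ccc2nccc(C(OC)C3CC4CC[N+]3([CH-]C(=O)OC)CC4C=C)c2c1 | intermediate (not isolated)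
11 | 3-(benzyloxy)-5-hydroxy-2-methylidene-6-(2-methylpropanoyl)cyclohexa-3,5-dien-1-one (ortho-quinone methide) | CC(C)C(=O)C1=C(O)C=C(OCc2ccccc2)C(=C)C1=O | intermediate (not isolated)
12 | betaine: 9-O-methylquinidinium or -quininium bearing on nitrogen the (2R)-1-methoxy-1-oxo-3-arylpropan-2-yl group, aryl = 6-(benzyloxy)-4-hydroxy-3-(2-methylpropanoyl)-2-oxidophenyl | COc1ccc2nccc(C(OC)C3CC4CC[N+]3([C@@H](C(=O)OC)Cc5c([O-])c(C(=O)C(C)C)c(O)cc5OCc6ccccc6)CC4C=C)c2c1 | intermediate (not isolated)
13 | methyl (2S)-4-(benzyloxy)-6-hydroxy-7-(2-methylpropanoyl)-2,3-dihydro-1-benzofuran-2-carboxylate | O1[C@H](C(=O)OC)Cc2c(OCc3ccccc3)cc(O)c(C(=O)C(C)C)c12 | intermediate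
14 | 1-[(2S)-2-acetyl-4-(benzyloxy)-6-hydroxy-2,3-dihydro-1-benzofuran-7-yl]-2-methylpropan-1-one | O1[C@H](C(C)=O)Cc2c(OCc3ccccc3)cc(O)c(C(=O)C(C)C)c12 | intermediate (not isolated)
15 | 1-[(2S)-4-(benzyloxy)-6-hydroxy-2-(2-hydroxypropan-2-yl)-2,3-dihydro-1-benzofuran-7-yl]-2-methylpropan-1-one | O1[C@H](C(C)(C)O)Cc2c(OCc3ccccc3)cc(O)c(C(=O)C(C)C)c12 | intermediate
16 | 1-[(2S)-4,6-dihydroxy-2-(2-hydroxypropan-2-yl)-2,3-dihydro-1-benzofuran-7-yl]-2-methylpropan-1-one | O1[C@H](C(C)(C)O)Cc2c(O)cc(O)c(C(=O)C(C)C)c12 | intermediate
17 | prenyl bromide (1-bromo-3-methylbut-2-ene) | CC(C)=CCBr | starting material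
18 | 1-[(2S)-4,6-dihydroxy-2-(2-hydroxypropan-2-yl)-5-(3-methylbut-2-en-1-yl)-2,3-dihydro-1-benzofuran-7-yl]-2-methylpropan-1-one | O1[C@H](C(C)(C)O)Cc2c(O)c(CC=C(C)C)c(O)c(C(=O)C(C)C)c12 | intermediate (not isolated)
19 | garcinielliptone HD, (2S,7Z)-7-(1-hydroxy-2-methylpropylidene)-2-(2-hydroxypropan-2-yl)-5,5-bis(3-methylbut-2-en-1-yl)-2,3-dihydro-1-benzofuran-4,6(5H,7H)-dione | CC(C)=CCC1(CC=C(C)C)C(=O)C2=C(O[C@H](C(C)(C)O)C2)/C(=C(/O)C(C)C)C1=O | target

Total step count: 7
Longest linear sequence: 7 steps (1 to 19)

Steps most likely to fail

Step 4. The ring closure may proceed without discrimination between the two epimerising betaines. The quinone methide may instead be captured by the nucleophilic ring carbon of unreacted phenoxide, leading to methylene bridging between two arenes. The betaine may lose the amine by Hofmann-type elimination, and the product ester may racemise under prolonged exposure to base. The fallback uses known chemistry only, sets out from 4 and rejoins at 15, bypassing steps 3 to 5. C-Prenylation of 4 with one equivalent of 17 (NaOMe, MeOH, 0 °C) at one of the two equivalent ring positions should give 1-[4-(benzyloxy)-2,6-dihydroxy-3-(3-methylbut-2-en-1-yl)phenyl]-2-methylpropan-1-one F1. Silylation of both phenols (TBSOTf, 2,6-lutidine, CH2Cl2) should give 1-[4-(benzyloxy)-2,6-bis{[tert-butyl(dimethyl)silyl]oxy}-3-(3-methylbut-2-en-1-yl)phenyl]-2-methylpropan-1-one F2. Shi epoxidation of the prenyl alkene (D-fructose-derived ketone, KHSO5, K2CO3 buffer, MeCN/dimethoxymethane/H2O, 0 °C) should give 1-[4-(benzyloxy)-2,6-bis{[tert-butyl(dimethyl)silyl]oxy}-3-{[(2R)-3,3-dimethyloxiran-2-yl]methyl}phenyl]-2-methylpropan-1-one F3. Bu4NF in THF then removes the silyl groups, and the phenoxide ortho to the side chain should open the epoxide at its secondary carbon (5-exo-tet, inversion) to give 15 with the (2S) configuration.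

Step 7. The phenoxides may be alkylated on oxygen, the reaction may stall after the first prenyl group, or the second group may enter at a substituted ring carbon. The fallback sets out from 16 and rejoins at 19. Palladium-catalysed allylation (allyl methyl carbonate, Pd(PPh3)4 as a zerovalent palladium source, THF, rt) delivers a soft π-allyl electrophile that should be taken up at carbon twice, giving (2S,7Z)-7-(1-hydroxy-2-methylpropylidene)-2-(2-hydroxypropan-2-yl)-5,5-di(prop-2-en-1-yl)-2,3-dihydro-1-benzofuran-4,6(5H,7H)-dione F4. Cross-metathesis of both allyl groups with excess 2-methyl-2-butene (second-generation Grubbs catalyst, CH2Cl2, 40 °C) should then give 19.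

Step 3. The activated hydroxymethyl intermediate may be captured by the ring carbon of a second molecule of 4 instead of by sulfinate (methylene bridging), or a second sulfonylmethyl group may enter at the other open position. The fallback sets out from 4 and rejoins at 7. Aminomethylation with the preformed iminium salt dimethylmethylideneammonium iodide (1.0 equiv, CH2Cl2, rt) avoids free formaldehyde and should give the Mannich base 1-{4-(benzyloxy)-3-[(dimethylamino)methyl]-2,6-dihydroxyphenyl}-2-methylpropan-1-one F5. Heating F5 with sodium p-toluenesulfinate in AcOH/DMF should replace the protonated dimethylamino group by sulfinate (elimination–addition at the benzylic carbon) and give 7.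

Further compounds
F1 | step 4 | 1-[4-(benzyloxy)-2,6-dihydroxy-3-(3-methylbut-2-en-1-yl)phenyl]-2-methylpropan-1-one | CC(C)C(=O)c1c(O)cc(OCc2ccccc2)c(CC=C(C)C)c1O
F2 | step 4 | 1-[4-(benzyloxy)-2,6-bis{[tert-butyl(dimethyl)silyl]oxy}-3-(3-methylbut-2-en-1-yl)phenyl]-2-methylpropan-1-one | CC(C)C(=O)c1c(O[Si](C)(C)C(C)(C)C)cc(OCc2ccccc2)c(CC=C(C)C)c1O[Si](C)(C)C(C)(C)C
F3 | step 4 | 1-[4-(benzyloxy)-2,6-bis{[tert-butyl(dimethyl)silyl]oxy}-3-{[(2R)-3,3-dimethyloxiran-2-yl]methyl}phenyl]-2-methylpropan-1-one | CC(C)C(=O)c1c(O[Si](C)(C)C(C)(C)C)cc(OCc2ccccc2)c(C[C@H]3OC3(C)C)c1O[Si](C)(C)C(C)(C)C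
F4 | step 7 | (2S,7Z)-7-(1-hydroxy-2-methylpropylidene)-2-(2-hydroxypropan-2-yl)-5,5-di(prop-2-en-1-yl)-2,3-dihydro-1-benzofuran-4,6(5H,7H)-dione | C=CCC1(CC=C)C(=O)C2=C(O[C@H](C(C)(C)O)C2)/C(=C(/O)C(C)C)C1=O
F5 | step 3 | 1-{4-(benzyloxy)-3-[(dimethylamino)methyl]-2,6-dihydroxyphenyl}-2-methylpropan-1-one | CC(C)C(=O)c1c(O)cc(OCc2ccccc2)c(CN(C)C)c1O
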